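I decided to reckon this flask by counting turnovers of the charge.

in all of them: substrate 0.043 M

| run | partner | remark | time |
|---|---|---|---|
| east | 3.5 equiv | run made earlier |  |
| north | 5.5 equiv | run made earlier |  |
| flask | 2.50 equiv |  | 50 min |

| run | time / min | substrate / % | mono adduct / % |
|---|---|---|---|
| east | 5.00 | 14 | 77 |
| east | 12.0 | 4 | 82 |
| east | 25.0 | 0 | 67 |
| east | 60.0 | 2 | 33 |
| north | 5.00 | 7 | 83 |
| north | 12.0 | 1 | 66 |
| north | 25.0 | 0 | 42 |
| north | 60.0 | 0 | 1 |

(readings scatter by 1.5 percentage points)

- amount of substrate at 50 min, in percent of the substrate charged
- amount of mono adduct at 50 min, in percent of the substrate charged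
- amount of double product at 50 min, in percent of the substrate charged

- amounts and yields of mono adduct count crystals too
- given per volume of solution although it is solid: crystals
- steps under discussion: mono adduct <-> isomer of the product; partner + mono adduct -> double product; crystals <-> mono adduct; substrate + partner -> mono adduct

In the east run the mono adduct lost 34 percentage points between 25.0 min and 60.0 min. Read as a straight, pseudo-zero-order fall, that would spend a whole charge in 103 min. I took free partner as the charge less one equivalent for the substrate reacted and one more for each equivalent of double product, reading what the mono adduct had lost as double product, and the mean there was 2.00 equiv. So the readings gave a value for the turnover time at one equivalent of free partner: 206 min. The north run read 219 min.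

Then I drew the flask's curve. Scaling east's substrate reading by partner gave me an estimated substrate half-life of 2.47 min, so I drew the mono adduct rising steeply, by about half the charge in that time. With 1.50 equiv free, a charge turned over in 137 min. In my reckoning, making fell to that drain with 2.59% substrate left, which put the knee near 13.0 min and the peak of mono adduct near 87.9%. From there I drew the line down, flattening slightly as free partner fell. Over 50 min at a mean of 1.32 equiv free, the count was 0.320 charges, less than one, so I expected 32.0% double product.

The forecast gave 0.3% substrate, 62% mono adduct and 35% double product, 3 points more double product than my count, on a loss “zero order in mono adduct and first order in free partner”.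

The flask gave 0.00894% substrate, 62.3% mono adduct and 34.7% double product.

    mono adduct ⇌ isomer of the product (K = 0.490, k = 0.00910 s⁻¹)
    partner + mono adduct → double product (k = 0.0320 M⁻¹ s⁻¹)
    crystals ⇌ mono adduct, rate k3*(cs3 - [mono adduct]) while solid is left; crystals form when [mono adduct] > cs3 (solubility = 2.60 mM, k = 1.40 s⁻¹)
    substrate + partner → mono adduct (k = 0.0520 M⁻¹ s⁻¹)

The same count went to the neighbour charged with 10.0 equiv of partner. With a mean of 8.50 equiv free, a charge turned over in 24.2 min, shorter than the 50 min allowed, so the count reached 2.07 charges where one was there to spend. That neighbour held 0% mono adduct and >99.9% double product at 50.0 min, with 80.0% of its partner charge left.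

The numbers in the tables are calculated with constants of no real substance; scatter was added.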